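**Retrosynthetic overview** (germacrane numbering: C6 = CHOH, C7 = CH‑iPr, C8 = CH‑O‑aroyl; olefins C1=C10 and C4=C5, both Z)
1. Target ⇐ its 11,12‑dehydro compound with the phenol as acetate; the last two steps only saturate the isopropenyl group and free the phenol.
2. Ring (the only ring formed; the benzene ring is bought): C6–C7, the bond nature makes by 1,10‑cyclisation of a farnesyl chain. It is closed with reversed polarity on the fully oxygenated chain, ester in place: a C12 allylchromium (from CrCl2) adds through C7 to the C6 (2Z)‑enal and sets C6 and C7 from C8 in the same event. A Lewis‑acid (cationic) closure is ruled out because the 2Z‑enal would close the six‑membered ring onto C1=C10 first.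
3. Open (2Z,6Z,10E)‑chain ⇐ neryl acetate 1 (C1–C6, C15; a Z‑selective iodoethylidene Wittig reaction adds C10, C14), (R)‑epichlorohydrin 2 (C7–C9 and the C8 stereocentre), 4‑(acetyloxy)benzoyl chloride 3 (ester) and 3‑bromo‑2‑methylpropene 4 (C11–C13, by cross‑metathesis).

Assumption: the SMILES is taken as written, i.e. the (1(10)Z,4Z)‑germacradiene with 6S,7R,8R configuration (OH and ester cis to each other, isopropyl trans to both).

**Step 1**
Reactants: 1 neryl acetate
Product: 5 (2Z)-3-methyl-6-oxohex-2-en-1-yl acetate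
Conditions: O3 (1.0 equiv), CH2Cl2/pyridine, −78 °C; Me2S, −78 °C to rt
Reagents that add atoms: ozone, [O-][O+]=O
Why: Chemoselective ozonolysis, in which the electron‑rich 6,7‑olefin is cleaved (acetone is lost) while the 2,3‑olefin, deactivated by the allylic acetate, survives with its Z geometry; no stereocentre is formed.

**Step 2**
Reactants: 5 (2Z)-3-methyl-6-oxohex-2-en-1-yl acetate
Product: 6 (2Z,6Z)-7-iodo-3-methylocta-2,6-dien-1-yl acetate
Conditions: [Ph3PEt]I, n-BuLi, THF, rt; I2, −78 °C; NaN(SiMe3)2, −20 °C; 5, −78 to −20 °C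
Reagents that add atoms: ethyltriphenylphosphonium iodide, CC[P+](c1ccccc1)(c1ccccc1)c1ccccc1.[I-]; iodine, II
Why: Stork–Zhao α‑iodoalkylidene Wittig olefination, in which the non‑stabilised iodo ylide gives under kinetic control the (Z)-2-iodoalk-2-ene with iodine cis to the chain (this fixes the later C1=C10 geometry), and the acetate is not attacked at −78 °C.

**Step 3**
Reactants: 6 (2Z,6Z)-7-iodo-3-methylocta-2,6-dien-1-yl acetate; 2 (R)-epichlorohydrin
Product: 9 (2Z,6Z,9R)-10-chloro-3,7-dimethyldeca-2,6-diene-1,9-diol, via lithium alkoxide 7 (not isolated), via alkenylmagnesium bromide 8 (not isolated)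
Conditions: MeLi (2.1 equiv), Et2O, −78 °C; t-BuLi (2.1 equiv), −78 °C; MgBr2·OEt2, −78 to −40 °C; CuI (10 mol%), 2, −40 °C; H2O
Reagents that add atoms: none
Why: MeLi first removes the acetate (ester cleavage to the lithium alkoxide), iodine–lithium exchange and transmetalation then give the alkenylmagnesium bromide with retention of the Z geometry, and its CuI‑catalysed SN2 opening of the epoxide at the CH2 terminus forms C9–C10 while the C8 stereocentre is taken unchanged from 2 because no bond to it is broken.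

**Step 4**
Reactants: 9 (2Z,6Z,9R)-10-chloro-3,7-dimethyldeca-2,6-diene-1,9-diol
Product: 11 (2Z,6Z,9R)-3,7-dimethylundeca-2,6,10-triene-1,9-diol, via epoxide 10 (not isolated)
Conditions: Me3S+ I− (6 equiv), n-BuLi (6 equiv), THF, −10 °C to rt; H2O
Reagents that add atoms: trimethylsulfonium iodide, C[S+](C)C.[I-]
Why: One‑carbon homologation of an epoxide to an allylic alcohol with dimethylsulfonium methylide, in which base closes the chlorohydrin to the terminal epoxide, the ylide opens it at CH2 and the betaine eliminates Me2S to leave the vinyl group; the C8–O bond is never broken, so the R configuration is kept.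

**Step 5**
Reactants: 11 (2Z,6Z,9R)-3,7-dimethylundeca-2,6,10-triene-1,9-diol
Product: 12 (2Z,6Z,9R)-9-hydroxy-3,7-dimethylundeca-2,6,10-trienal
Conditions: TEMPO (10 mol%), PhI(OAc)2 (1.1 equiv), CH2Cl2, rt
Reagents that add atoms: none
Why: Oxoammonium (TEMPO) oxidation, which takes the primary allylic alcohol much faster than the secondary one and does not isomerise the Z‑enal under these neutral conditions; no stereocentre is touched.

**Step 6**
Reactants: 12 (2Z,6Z,9R)-9-hydroxy-3,7-dimethylundeca-2,6,10-trienal; 3 4-(acetyloxy)benzoyl chloride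
Product: 13 (3R,5Z,9Z)-5,9-dimethyl-11-oxoundeca-1,5,9-trien-3-yl 4-(acetyloxy)benzoate
Conditions: pyridine, CH2Cl2, 0 °C to rt
Reagents that add atoms: none
Why: Acylation of the secondary alcohol by the acid chloride (nucleophilic acyl substitution at the acyl carbon, so C8 keeps its configuration); the acid chloride reacts far faster than the phenolic acetate, so no acetyl transfer occurs.

**Step 7**
Reactants: 13 (3R,5Z,9Z)-5,9-dimethyl-11-oxoundeca-1,5,9-trien-3-yl 4-(acetyloxy)benzoate; 4 3-bromo-2-methylpropene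
Product: 14 (2E,4R,6Z,10Z)-1-bromo-2,6,10-trimethyl-12-oxododeca-2,6,10-trien-4-yl 4-(acetyloxy)benzoate
Conditions: 4 (10 equiv), second-generation Hoveyda–Grubbs catalyst RuCl2(H2IMes)(=CH-C6H4-2-OiPr) (10 mol%), CH2Cl2, 40 °C
Reagents that add atoms: none
Why: Olefin cross‑metathesis, in which only the monosubstituted vinyl group is open to the ruthenium carbene (the trisubstituted Z‑olefins and the conjugated enal are inert, and 4 cannot homodimerise), giving mainly the E‑bromide; no stereocentre is formed and the minor Z‑isomer is carried on because both equilibrate to the same allylchromium in step 8.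

**Step 8**
Reactants: 14 (2E,4R,6Z,10Z)-1-bromo-2,6,10-trimethyl-12-oxododeca-2,6,10-trien-4-yl 4-(acetyloxy)benzoate
Product: 16 (1R,2R,3S,4Z,8Z)-3-hydroxy-5,9-dimethyl-2-(prop-1-en-2-yl)cyclodeca-4,8-dien-1-yl 4-(acetyloxy)benzoate, via allylchromium dichloride 15 (not isolated)
Conditions: CrCl2 (10 equiv), THF, 25 °C, slow addition of 14 (final 2 mM); H2O
Reagents that add atoms: none
Why: Intramolecular Nozaki–Hiyama allylation (the polarity‑reversed counterpart of the 1,10‑cyclisation of a farnesyl chain), in which two CrCl2 turn the bromide into a trivalent allylchromium that adds through its γ‑carbon C7 to the tethered aldehyde in a chair Zimmerman–Traxler transition state with the aldehyde chain and the E‑allyl substituent both pseudo‑equatorial (6S,7R relationship) and with C8–H eclipsing the alkene to avoid 1,3‑allylic strain with the C13 methyl, so that C6 bonds anti to the C8–O bond and OH, isopropenyl and ester all end pseudo‑equatorial on the new ring (6S,7R,8R); esters and the Z‑enal are inert to CrCl2, and only the ten‑membered ring can form because an allylmetal, not a cation, is the reactive partner.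

**Step 9**
Reactants: 16 (1R,2R,3S,4Z,8Z)-3-hydroxy-5,9-dimethyl-2-(prop-1-en-2-yl)cyclodeca-4,8-dien-1-yl 4-(acetyloxy)benzoate
Product: 17 (1R,2R,3S,4Z,8Z)-3-hydroxy-5,9-dimethyl-2-(propan-2-yl)cyclodeca-4,8-dien-1-yl 4-(acetyloxy)benzoate
Conditions: H2 (1 atm), RhCl(PPh3)3 (10 mol%), benzene, rt
Reagents that add atoms: none
Why: Homogeneous hydrogenation with RhCl(PPh3)3, which reduces the 1,1‑disubstituted isopropenyl olefin and leaves the two trisubstituted ring olefins, the esters and the allylic alcohol alone; the new isopropyl carbon is not a stereocentre.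

**Step 10**
Reactants: 17 (1R,2R,3S,4Z,8Z)-3-hydroxy-5,9-dimethyl-2-(propan-2-yl)cyclodeca-4,8-dien-1-yl 4-(acetyloxy)benzoate
Product: 18 (1R,2R,3S,4Z,8Z)-3-hydroxy-5,9-dimethyl-2-(propan-2-yl)cyclodeca-4,8-dien-1-yl 4-hydroxybenzoate
Conditions: N2H4·AcOH (1.5 equiv), DMF, 0 °C to rt
Reagents that add atoms: none
Why: Hydrazinolysis of the phenolic acetate (an aryl ester is far more electrophilic than the secondary alkyl benzoate) under buffered, near‑neutral conditions that do not promote 1,3‑acyl migration to the C6 hydroxyl; no stereocentre is touched.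

**Compound list**
1 | neryl acetate, (2Z)-3,7-dimethylocta-2,6-dien-1-yl acetate | CC(=O)OC/C=C(/C)CCC=C(C)C | starting material
2 | (R)-epichlorohydrin, (2R)-2-(chloromethyl)oxirane | ClC[C@H]1CO1 | starting material
3 | 4-(acetyloxy)benzoyl chloride | CC(=O)Oc1ccc(cc1)C(Cl)=O | starting material
4 | 3-bromo-2-methylpropene (methallyl bromide) | CC(=C)CBr | starting material
5 | (2Z)-3-methyl-6-oxohex-2-en-1-yl acetate | CC(=O)OC/C=C(/C)CCC=O | intermediate
6 | (2Z,6Z)-7-iodo-3-methylocta-2,6-dien-1-yl acetate | CC(=O)OC/C=C(/C)CC/C=C(/C)I | intermediate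
7 | lithium (2Z,6Z)-7-iodo-3-methylocta-2,6-dien-1-olate (formed in the flask) | [Li+].[O-]C/C=C(/C)CC/C=C(/C)I | intermediate
8 | lithium (2Z,6Z)-7-(bromomagnesio)-3-methylocta-2,6-dien-1-olate (formed in the flask) | [Li+].[O-]C/C=C(/C)CC/C=C(/C)[Mg]Br | intermediate
9 | (2Z,6Z,9R)-10-chloro-3,7-dimethyldeca-2,6-diene-1,9-diol | OC/C=C(/C)CC/C=C(/C)C[C@@H](O)CCl | intermediate
10 | (2Z,6Z)-3,7-dimethyl-8-[(2R)-oxiran-2-yl]octa-2,6-dien-1-ol (formed in the flask) | OC/C=C(/C)CC/C=C(/C)C[C@@H]1CO1 | intermediate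
11 | (2Z,6Z,9R)-3,7-dimethylundeca-2,6,10-triene-1,9-diol | OC/C=C(/C)CC/C=C(/C)C[C@@H](O)C=C | intermediate
12 | (2Z,6Z,9R)-9-hydroxy-3,7-dimethylundeca-2,6,10-trienal | O=C/C=C(/C)CC/C=C(/C)C[C@@H](O)C=C | intermediate
13 | (3R,5Z,9Z)-5,9-dimethyl-11-oxoundeca-1,5,9-trien-3-yl 4-(acetyloxy)benzoate | O=C/C=C(/C)CC/C=C(/C)C[C@@H](OC(=O)c1ccc(OC(C)=O)cc1)C=C | intermediate
14 | (2E,4R,6Z,10Z)-1-bromo-2,6,10-trimethyl-12-oxododeca-2,6,10-trien-4-yl 4-(acetyloxy)benzoate | O=C/C=C(/C)CC/C=C(/C)C[C@@H](OC(=O)c1ccc(OC(C)=O)cc1)/C=C(\C)CBr | intermediate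
15 | dichloro[(2E,4R,6Z,10Z)-4-{[4-(acetyloxy)benzoyl]oxy}-2,6,10-trimethyl-12-oxododeca-2,6,10-trien-1-yl]chromium, trivalent chromium (formed in the flask) | O=C/C=C(/C)CC/C=C(/C)C[C@@H](OC(=O)c1ccc(OC(C)=O)cc1)/C=C(\C)C[Cr](Cl)Cl | intermediate
16 | (1R,2R,3S,4Z,8Z)-3-hydroxy-5,9-dimethyl-2-(prop-1-en-2-yl)cyclodeca-4,8-dien-1-yl 4-(acetyloxy)benzoate | C/C1=C/[C@H](O)[C@@H](C(C)=C)[C@H](OC(=O)c2ccc(OC(C)=O)cc2)C/C(C)=C\CC1 | intermediate
17 | (1R,2R,3S,4Z,8Z)-3-hydroxy-5,9-dimethyl-2-(propan-2-yl)cyclodeca-4,8-dien-1-yl 4-(acetyloxy)benzoate | C/C1=C/[C@H](O)[C@@H](C(C)C)[C@H](OC(=O)c2ccc(OC(C)=O)cc2)C/C(C)=C\CC1 | intermediate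
18 | (1R,2R,3S,4Z,8Z)-3-hydroxy-5,9-dimethyl-2-(propan-2-yl)cyclodeca-4,8-dien-1-yl 4-hydroxybenzoate | C/C1=C/[C@H](O)[C@@H](C(C)C)[C@H](OC(=O)c2ccc(O)cc2)C/C(C)=C\CC1 | target

**Totals**
Total step count: 10. Longest linear sequence: 10 steps (1 → 18); 2, 3 and 4 are bought.

**Steps most likely to fail, with fallbacks**

Ring closure, step 8 (highest risk). The allylchromium carries an acyloxy group δ to the metal, so it may lose the carboxylate by reductive 1,4‑elimination to a diene, or the aroyl group may shift to the new C6 chromium alkoxide. The facial bias from C8 rests on a conformational argument, not on a close precedent. The fallback sets out from 12 and comes back at 16: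
- 12 is silylated (t‑BuMe2SiCl, imidazole, DMF) to the silyl ether (2Z,6Z,9R)-9-[(tert-butyldimethylsilyl)oxy]-3,7-dimethylundeca-2,6,10-trienal F1.
- Cross‑metathesis with 4 under the step 7 conditions gives the allylic bromide F2.
- CrCl2 under the step 8 conditions closes the ring to the hydroxy silyl ether F3; a silyl ether cannot leave or migrate here, and the bulkier C8 substituent reinforces attack anti to C8–O.
- The C6 hydroxyl is masked as the 4‑methoxybenzyl ether F4 (4‑methoxybenzyl trichloroacetimidate, cat. La(OTf)3; acidic, so no silyl migration).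
- Bu4NF/AcOH frees the C8 alcohol F5, and 3/pyridine gives the ester F6.
- DDQ (CH2Cl2, pH 7 buffer) removes the benzyl ether and rejoins the route at 16.

Cross‑metathesis, step 7. Both partners are slow (a hindered secondary allylic ester and a 1,1‑disubstituted allylic halide), so conversion may stall, and the E/Z ratio is modest. The fallback sets out from 11 and comes back at 14:
- 11 is monosilylated at the primary hydroxyl (Et3SiCl, imidazole, −78 °C) to the triethylsilyl ether F7 and acylated with 3/pyridine to the ester F8.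
- Cross‑metathesis with methacrolein (same ruthenium catalyst; conjugated 1,1‑disubstituted enals are the best‑behaved partners for E‑trisubstituted olefins) gives the E‑enal F9.
- NaBH4/CeCl3 (−78 °C) gives the allylic alcohol F10, and CBr4/PPh3 the bromide F11.
- A Swern oxidation ((COCl)2, DMSO; Et3N), which converts a primary triethylsilyl ether directly into the aldehyde, delivers geometrically pure 14.

Hydrogenation, step 9. The isopropenyl group sits between two substituted ring carbons and may react slowly with the rhodium catalyst, and forcing conditions could start to reduce or shift the ring olefins. The fallback sets out from 16 and comes back at 17: metal‑free diimide reduction (2‑nitrobenzenesulfonylhydrazide, Et3N, CH2Cl2, rt, run to partial conversion and recycled), which discriminates by olefin substitution only. It makes no new compound (F0).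

**Further compounds**
F1 | step 8 | (2Z,6Z,9R)-9-[(tert-butyldimethylsilyl)oxy]-3,7-dimethylundeca-2,6,10-trienal | O=C/C=C(/C)CC/C=C(/C)C[C@@H](O[Si](C)(C)C(C)(C)C)C=C
F2 | step 8 | (2Z,6Z,9R,10E)-12-bromo-9-[(tert-butyldimethylsilyl)oxy]-3,7,11-trimethyldodeca-2,6,10-trienal | O=C/C=C(/C)CC/C=C(/C)C[C@@H](O[Si](C)(C)C(C)(C)C)/C=C(\C)CBr
F3 | step 8 | (1S,2Z,6Z,9R,10R)-9-[(tert-butyldimethylsilyl)oxy]-3,7-dimethyl-10-(prop-1-en-2-yl)cyclodeca-2,6-dien-1-ol | C/C1=C/[C@H](O)[C@@H](C(C)=C)[C@H](O[Si](C)(C)C(C)(C)C)C/C(C)=C\CC1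
F4 | step 8 | 4-methoxybenzyl ether of F3 at the C6 hydroxyl | C/C1=C/[C@H](OCc2ccc(OC)cc2)[C@@H](C(C)=C)[C@H](O[Si](C)(C)C(C)(C)C)C/C(C)=C\CC1
F5 | step 8 | C8 alcohol obtained from F4 by desilylation (C6 4-methoxybenzyl ether retained) | C/C1=C/[C@H](OCc2ccc(OC)cc2)[C@@H](C(C)=C)[C@H](O)C/C(C)=C\CC1
F6 | step 8 | C6 4-methoxybenzyl ether of 16 | C/C1=C/[C@H](OCc2ccc(OC)cc2)[C@@H](C(C)=C)[C@H](OC(=O)c2ccc(OC(C)=O)cc2)C/C(C)=C\CC1
F7 | step 7 | (3R,5Z,9Z)-5,9-dimethyl-11-[(triethylsilyl)oxy]undeca-1,5,9-trien-3-ol | CC[Si](CC)(CC)OC/C=C(/C)CC/C=C(/C)C[C@@H](O)C=C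
F8 | step 7 | (3R,5Z,9Z)-5,9-dimethyl-11-[(triethylsilyl)oxy]undeca-1,5,9-trien-3-yl 4-(acetyloxy)benzoate | CC[Si](CC)(CC)OC/C=C(/C)CC/C=C(/C)C[C@@H](OC(=O)c1ccc(OC(C)=O)cc1)C=C
F9 | step 7 | (2E,4R,6Z,10Z)-2,6,10-trimethyl-1-oxo-12-[(triethylsilyl)oxy]dodeca-2,6,10-trien-4-yl 4-(acetyloxy)benzoate | CC[Si](CC)(CC)OC/C=C(/C)CC/C=C(/C)C[C@@H](OC(=O)c1ccc(OC(C)=O)cc1)/C=C(\C)C=O
F10 | step 7 | (2E,4R,6Z,10Z)-1-hydroxy-2,6,10-trimethyl-12-[(triethylsilyl)oxy]dodeca-2,6,10-trien-4-yl 4-(acetyloxy)benzoate | CC[Si](CC)(CC)OC/C=C(/C)CC/C=C(/C)C[C@@H](OC(=O)c1ccc(OC(C)=O)cc1)/C=C(\C)CO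
F11 | step 7 | (2E,4R,6Z,10Z)-1-bromo-2,6,10-trimethyl-12-[(triethylsilyl)oxy]dodeca-2,6,10-trien-4-yl 4-(acetyloxy)benzoate | CC[Si](CC)(CC)OC/C=C(/C)CC/C=C(/C)C[C@@H](OC(=O)c1ccc(OC(C)=O)cc1)/C=C(\C)CBr
F0 | step 9 | none | none
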